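**Assumptions (one line each)**
- Commercial starting materials: methyl 3-(4-hydroxyphenyl)propanoate, 5-methoxyresorcinol, 1-bromo-4-(methoxymethoxy)benzene, 4-hydroxybenzaldehyde.
- The BINOL catalyst enantiomer used is the one that gives the (S)-diarylmethine.
- The target has (3S,7S) centres and E,E alkenes. I read both centres as S from the SMILES.

## Retrosynthesis
1. Calyxin B ⇒ Claisen–Schmidt disconnection of the chalcone to acetophenone 17 plus 4-hydroxybenzaldehyde. Acetophenone 17 comes from Friedel–Crafts acetylation of resorcinol 16. Its two free ring positions are equivalent, so regiochemistry is fixed by symmetry.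
2. 16 ⇒ **new key step**: BINOL-catalysed asymmetric alkenylation of a phloroglucinol-derived o-quinone methide (from benzhydrol 14) with chiral (E)-alkenylboronic acid 8. This sets the C7 diarylmethine centre and keeps the E-alkene.
3. Benzhydrol 14 ⇐ directed ortho-metalation of 1-methoxy-3,5-bis(MOM-oxy)benzene at the carbon flanked by both OMOM groups (this fixes C-4 regiochemistry), then an aryl Grignard addition.
4. Acid 8 ⇐ (S)-alkynol from Jacobsen hydrolytic kinetic resolution (HKR) of an epoxide plus acetylide opening. This sets the C3 carbinol. No new rings are formed, so the three arenes come from commercial materials.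

## Route

**Step 1**
Reactants: 1 (methyl 3-(4-hydroxyphenyl)propanoate)
Product: 2 (methyl 3-[4-(methoxymethoxy)phenyl]propanoate)
Conditions: MOMCl, iPr2NEt, CH2Cl2, 0 °C→rt
Reagents that add atoms: MOMCl, ClCOC
Why: Williamson-type O-protection gives a MOM ether that survives the later organometallic, hydroboration and base steps.

**Step 2**
Reactants: 2
Product: 3 (3-[4-(methoxymethoxy)phenyl]propanal)
Conditions: DIBAL-H, CH2Cl2, –78 °C
Reagents that add atoms: none
Why: Low-temperature DIBAL stops the ester reduction at the aldehyde; the MOM ether is untouched.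

**Step 3**
Reactants: 3
Product: 4 (racemic 2-{2-[4-(methoxymethoxy)phenyl]ethyl}oxirane)
Conditions: Me3S+ I–, n-BuLi, THF, –10 °C→rt
Reagents that add atoms: trimethylsulfonium iodide, C[S+](C)C.[I-] (supplies CH2)
Why: Corey–Chaykovsky epoxidation of an aldehyde with a sulfonium ylide.

**Step 4**
Reactants: 4
Product: 5 ((S)-2-{2-[4-(methoxymethoxy)phenyl]ethyl}oxirane)
Conditions: (S,S)-(salen)Co(III)OAc (0.5 mol%), H2O (0.55 equiv), THF, 0 °C→rt, 18 h
Reagents that add atoms: none (water ends up in the diol by-product)
Why: Jacobsen hydrolytic kinetic resolution; the (S,S) catalyst hydrolyses the (R)-epoxide and leaves the (S)-epoxide, which sets the C3 configuration.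

**Step 5**
Reactants: 5
Product: 6 ((S)-1-[4-(methoxymethoxy)phenyl]hex-5-yn-3-ol)
Conditions: LiC≡CH·ethylenediamine, DMSO, 10→25 °C
Reagents that add atoms: lithium acetylide, [Li]C#C (supplies HC≡C–)
Why: SN2 opening at the terminal epoxide carbon leaves the stereocentre untouched, so (S)-epoxide gives (S)-alcohol (priorities O > CH2C≡ > CH2CH2Ar in both).

**Step 6**
Reactants: 6
Product: 7 ((S)-alkyne, secondary MOM ether)
Conditions: MOMCl, iPr2NEt, cat. NaI, CH2Cl2, reflux
Reagents that add atoms: MOMCl, ClCOC
Why: O-alkylation with retention; the same acid-removable protecting group on all phenols and the carbinol allows one global deprotection later.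

**Step 7**
Reactants: 7
Product: 8 ((E)-alkenylboronic acid, (S)-carbinol as MOM ether)
Conditions: catecholborane, neat→THF, 70 °C, 2 h; then H2O, rt
Reagents that add atoms: catecholborane, [H]B1Oc2ccccc2O1 (supplies B); water, O (hydrolysis to B(OH)2)
Why: syn-hydroboration of a terminal alkyne gives the E-alkenylboron, and hydrolysis of the catechol ester gives the acid. The remote stereocentre is unaffected.

**Step 8**
Reactants: 9 (5-methoxyresorcinol)
Product: 10 (1-methoxy-3,5-bis(methoxymethoxy)benzene)
Conditions: NaH (2.4 equiv), MOMCl, THF/DMF, 0 °C→rt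
Reagents that add atoms: MOMCl, ClCOC
Why: Double O-alkylation of the phenoxides installs the directing groups needed for regiospecific metalation.

**Step 9**
Reactants: 10
Product: 11 (2,6-bis(methoxymethoxy)-4-methoxybenzaldehyde)
Conditions: n-BuLi, THF, 0 °C, 1 h; then DMF, –78 °C→rt
Reagents that add atoms: DMF, CN(C)C=O (supplies CHO)
Why: Directed ortho-metalation occurs at the carbon flanked by two OMOM groups (cooperative chelation), placing the future diarylmethine carbon at the position between the two ring OH groups.

**Step 10**
Reactants: 11
Product: 12 (2-hydroxy-6-(methoxymethoxy)-4-methoxybenzaldehyde)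
Conditions: ZnBr2 (1.0 equiv), n-PrSH (3 equiv), CH2Cl2, 0 °C, 30 min
Reagents that add atoms: none
Why: Lewis-acid MOM cleavage stops after one group because the resulting Zn-chelated salicylaldehyde is deactivated; this desymmetrises the two equivalent ortho oxygens and frees the OH needed to form the o-quinone methide.

**Step 11**
Reactants: 12; 13 (1-bromo-4-(methoxymethoxy)benzene, converted to its Grignard reagent)
Product: 14 (racemic (2-hydroxy-6-(methoxymethoxy)-4-methoxyphenyl)[4-(methoxymethoxy)phenyl]methanol)
Conditions: 13, Mg, THF, reflux → ArMgBr; add 12 (2.5 equiv ArMgBr), THF, –78→0 °C; aq. NH4Cl; crude used immediately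
Reagents that add atoms: 4-(MOMO)phenylmagnesium bromide, COCOc1ccc([Mg]Br)cc1
Why: Grignard addition to an aldehyde (the first equivalent deprotonates the phenol) gives the o-hydroxybenzhydrol, the o-quinone methide precursor, as a racemate.

**Step 12 (key step)**
Reactants: 14; 8
Product: 15 (protected diarylheptanoid with (7S) diarylmethine, (3S) carbinol, E-alkene)
Conditions: 3,3′-diphenyl-BINOL (20 mol%, enantiomer chosen for the (7S) product), 8 (1.5 equiv), toluene, 4 Å MS, 50 °C, 48 h
Reagents that add atoms: none (the alkenyl group comes from 8)
Why: Proposed new method: a BINOL-catalysed Petasis-type 1,4-alkenylation of an o-quinone methide derived from a 2,4,6-trioxygenated (phloroglucinol) diaryl benzhydrol with an alkyl-alkenylboronic acid.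
- Mechanism: 14 condenses with 8 to a benzodioxaborin, and diol exchange gives a chiral BINOL-borate. Ionisation gives the phenoxide-bound o-quinone methide. Alkenyl transfer then goes through a six-membered boron-bound transition state to one face of the exocyclic carbon, creating the (S) diaryl CH centre with retention of E geometry.
- Closest known reaction: BINOL-catalysed boronate alkenylation of simple o-quinone methides. What is new here is the highly stabilised, electron-rich diaryl quinone methide and a boronic acid carrying a remote stereocentre.
- Stereocontrol: the C3 stereocentre is too remote to bias the face, so the catalyst controls it.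

**Step 13**
Reactants: 15
Product: 16 (diarylheptanoid resorcinol, all MOM groups removed)
Conditions: 3 M aq. HCl/THF/MeOH (1:2:2), 40 °C, 8 h, N2
Reagents that add atoms: none
Why: Acidolysis of four MOM ethers (ring, two aryl, one secondary alkyl). Neither stereocentre is touched, and the alkene and C7–H are stable to dilute acid at this temperature.

**Step 14**
Reactants: 16
Product: 17 (acetophenone bearing the diarylheptanoid at C-3′)
Conditions: BF3·OEt2 (5 equiv), AcOH (0.2 M), 45 °C, 4 h
Reagents that add atoms: acetic acid, CC(=O)O (supplies the acetyl group)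
Why: Friedel–Crafts acylation occurs on the most nucleophilic resorcinol ring. The two free positions (each between OMe and OH) are symmetry-equivalent, so one regioisomer forms, with the acetyl ortho to OMe and OH and para to the other OH as in the target.

**Step 15**
Reactants: 17; 18 (4-hydroxybenzaldehyde)
Product: 19 (calyxin B)
Conditions: 50% aq. KOH (10 equiv), 18 (3 equiv), EtOH, 25 °C, 48 h, N2; quench with AcOH
Reagents that add atoms: none (18 is the reactant supplying the aryl-CH= unit)
Why: Claisen–Schmidt aldol condensation gives the thermodynamic E-enone. The 6′-OMe and chelated 2′-OH disfavour flavanone closure, and the C3 and C7 centres are not involved.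

## Compound list
1 | methyl 3-(4-hydroxyphenyl)propanoate | COC(=O)CCc1ccc(O)cc1 | starting material
2 | methyl 3-[4-(methoxymethoxy)phenyl]propanoate | COC(=O)CCc1ccc(OCOC)cc1 | intermediate
3 | 3-[4-(methoxymethoxy)phenyl]propanal | O=CCCc1ccc(OCOC)cc1 | intermediate
4 | rac-2-{2-[4-(methoxymethoxy)phenyl]ethyl}oxirane | C1OC1CCc1ccc(OCOC)cc1 | intermediate
5 | (S)-2-{2-[4-(methoxymethoxy)phenyl]ethyl}oxirane | C1O[C@H]1CCc1ccc(OCOC)cc1 | intermediate
6 | (S)-1-[4-(methoxymethoxy)phenyl]hex-5-yn-3-ol | C#CC[C@@H](O)CCc1ccc(OCOC)cc1 | intermediate
7 | (S)-alkyne bis-MOM ether | C#CC[C@@H](OCOC)CCc1ccc(OCOC)cc1 | intermediate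
8 | (E)-alkenylboronic acid, (S)-carbinol as MOM ether | OB(O)/C=C/C[C@@H](OCOC)CCc1ccc(OCOC)cc1 | intermediate
9 | 5-methoxyresorcinol | COc1cc(O)cc(O)c1 | starting material
10 | 1-methoxy-3,5-bis(methoxymethoxy)benzene | COc1cc(OCOC)cc(OCOC)c1 | intermediate
11 | 2,6-bis(methoxymethoxy)-4-methoxybenzaldehyde | COc1cc(OCOC)c(C=O)c(OCOC)c1 | intermediate
12 | 2-hydroxy-6-(methoxymethoxy)-4-methoxybenzaldehyde | COc1cc(O)c(C=O)c(OCOC)c1 | intermediate
13 | 1-bromo-4-(methoxymethoxy)benzene | COCOc1ccc(Br)cc1 | starting material
14 | rac-(2-hydroxy-6-MOMO-4-methoxyphenyl)(4-MOMO-phenyl)methanol | COc1cc(O)c(C(O)c2ccc(OCOC)cc2)c(OCOC)c1 | intermediate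
15 | protected (3S,7S)-diarylheptanoid resorcinol | COc1cc(O)c([C@@H](/C=C/C[C@@H](OCOC)CCc2ccc(OCOC)cc2)c2ccc(OCOC)cc2)c(OCOC)c1 | intermediate
16 | deprotected diarylheptanoid resorcinol | COc1cc(O)c([C@@H](/C=C/C[C@@H](O)CCc2ccc(O)cc2)c2ccc(O)cc2)c(O)c1 | intermediate
17 | acetophenone | COc1cc(O)c([C@@H](/C=C/C[C@@H](O)CCc2ccc(O)cc2)c2ccc(O)cc2)c(O)c1C(C)=O | intermediate
18 | 4-hydroxybenzaldehyde | O=Cc1ccc(O)cc1 | starting material
19 | calyxin B | COc1cc(O)c([C@@H](/C=C/C[C@@H](O)CCc2ccc(O)cc2)c2ccc(O)cc2)c(O)c1C(=O)/C=C/c1ccc(O)cc1 | target

**Total steps:** 15.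
**Longest linear sequence:** 11 (compound 1 → 2 → 3 → 4 → 5 → 6 → 7 → 8 → 15 → 16 → 17 → 19, that is steps 1–7 and 12–15).

## Three steps most likely to fail

1. **Step 12 (proposed new step).** The phloroglucinol-derived o-quinone methide is very stabilised and only weakly electrophilic, so the reaction may be slow, racemic, or give poor ee.
   - Fallback (known chemistry): generate the same diaryl cation from 14 with BF3·OEt2 in the presence of the potassium (E)-alkenyltrifluoroborate of 8. This Petasis/Mayr-type alkenylation gives a roughly 1:1 mixture of C7 epimers, which is separated by preparative chiral-phase HPLC. The C3 centre is already fixed, and the (7S) isomer is assigned against the natural product.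
2. **Step 14.** The late Friedel–Crafts acylation on an electron-rich resorcinol carries two risks: retro-Friedel–Crafts ipso-protonation could racemise C7, and over-acylation or partial acetylation of the other phenols could lower the yield.
   - Fallback (changes the approach): install the acetyl earlier. Do ortho-lithiation of aldehyde 11 as its in-situ α-amino-alkoxide (Comins-type), trap at the carbon flanked by OMe and OMOM with a Weinreb acetamide, and carry the acyl ring through steps 10–13. Only the final aldol (step 15) is then needed after the diarylmethine is set.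
3. **Step 10.** Chelation-controlled mono-MOM cleavage may give bis-phenol or unreacted 11 instead of a clean mono-deprotection.
   - Fallback (changes the approach): make 12 from 2,4,6-trihydroxybenzaldehyde. Selective 4-O-methylation with MeI/K2CO3 gives 2,6-dihydroxy-4-methoxybenzaldehyde, then one OH is protected with a single equivalent of MOMCl and the mono-MOM product is separated chromatographically.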